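The numbers stand for no real mixture.

One hour was my unit and the fraction of the charge my measure; I followed rates, not amounts, in two flasks that share a recipe and differ in when they stop.

| flask | substrate | first nucleophile | second nucleophile | time |
|---|---|---|---|---|
| south-east | 0.020 M | 1.50 equiv | 4.00 equiv | 4.0 h |
| north-west | 0.020 M | 1.50 equiv | 4.00 equiv | 5.0 h |

    first nucleophile + target → over-reaction product (k1 = 0.0029 /M/s)
    substrate → intermediate (k2 = 1.2 × 10⁻⁴ /s)
    first nucleophile + intermediate → target (k3 = 0.39 /M/s)
    second nucleophile + intermediate → other capture product (k4 = 0.064 /M/s)
    second nucleophile → decomposed reagent (k5 = 1.7 × 10⁻⁴ /s)

* which of the two there is more of at the end, south-east (over-reaction product / target)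
* which of the two there is more of at the end, north-west (over-reaction product / target)
* target at the end, in percent of the substrate charged, south-east
* target at the end, in percent of the substrate charged, north-west

At the charges, intermediate had a half-life of 0.99 min against first nucleophile, far shorter than the 1.6 h of substrate, so I took each portion as captured at once.

At the start, the leak to other capture product ran at 0.438 of the rate to target. I replaced the spread of birth times by one moment, when half the substrate had gone, at 1.6 h. By then, in my reckoning, the decay of second nucleophile had multiplied the leak by 0.375. First nucleophile, taken one per substrate turned, stood at 0.667 of its charge, which divided the leak by that figure. The leak ratio became 0.246, and the birth share, the part of the intermediate taken by first nucleophile at that moment, came to 0.803.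

Target meanwhile met a pseudo-first-order drain of 0.313 /h at the full charge of first nucleophile. I let leak and over-reaction cancel in the use of first nucleophile, so its mean fraction from birth to end was 0.559 in south-east and 0.538 in north-west. Substrate turned, times birth share, times survival, gave me 43.4% target in south-east and 40.1% in north-west.

The forecast said target in both flasks, 43.2% in south-east and 43.9% in north-west: "it exceeds over-reaction product at both times". For north-west my figure was lower than the forecast's.

The simulation gave target ahead in south-east, 43.0% against 22.5%, and target ahead in north-west, 43.8% against 27.6%.

The later stop added 0.8 percentage points of target and 5.1 points of over-reaction product, and at 5.00 h in north-west target was made 1.03 times as fast as it was used up. Birth share times substrate turned gave 71.0% for north-west, where target plus over-reaction product stood at 71.4%. With 1.00 equiv of second nucleophile, I reckoned for the neighbour of north-west a birth share of 0.942, which gives 83.3%. That flask held 82.7% as target plus over-reaction product, with target at 53.6%.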